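**Retrosynthetic overview**
- Last disconnections are C–O: the phenol silyl ether, then the angelate ester of the primary allylic alcohol (angelic acid bought with its Z geometry).
- Key C–C disconnection: Cα–CH2OH of the (Z)-2-(hydroxymethyl)but-2-enoate, made by an intermolecular reductive aldol of a but-2-ynoate ester (as its α-alumino enoate) with formaldehyde; this also fixes the Z alkene.
- The but-2-ynoate is cut at the ester C–O into but-2-ynoic acid and the (S)-1-arylpropan-1-ol.
- The (S)-carbinol comes from catalytic enantioselective ethylation of silyl-protected 3-hydroxy-4,5-dimethoxybenzaldehyde.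
- No ring is formed; the benzene ring is bought in the aldehyde.

Assumption: the target is taken as the (S)-carbinol ester with both alkenes Z (methyl cis to the ester carbonyl), and monomeric formaldehyde, supplied as gas by cracking commercial paraformaldehyde in a separate generator, is counted as one commercial compound.

**Route**

Step 1
Reactants: 1 3-hydroxy-4,5-dimethoxybenzaldehyde; 2 chlorotriisopropylsilane
Product: 3 3,4-dimethoxy-5-[(triisopropylsilyl)oxy]benzaldehyde
Conditions: TIPSCl (1.2 equiv), imidazole (2.5 equiv), DMF, rt, 12 h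
Reagents that add atoms: chlorotriisopropylsilane, CC(C)[Si](Cl)(C(C)C)C(C)C
Why: Imidazole-promoted O-silylation (silyl ether protection) masks the only acidic OH so that it neither quenches Et2Zn nor is acylated later, and the bulky aryl silyl ether survives all later steps yet is removed by fluoride.

Step 2
Reactants: 3 3,4-dimethoxy-5-[(triisopropylsilyl)oxy]benzaldehyde; 4 diethylzinc
Product: 5 (S)-1-{3,4-dimethoxy-5-[(triisopropylsilyl)oxy]phenyl}propan-1-ol
Conditions: Et2Zn (2.2 equiv), (2S)-(−)-3-exo-(dimethylamino)isoborneol [(−)-DAIB, 5 mol%], toluene, 0 °C, 16 h; then sat. aq. NH4Cl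
Reagents that add atoms: diethylzinc, CC[Zn]CC
Why: Noyori-type amino-alcohol-catalysed enantioselective 1,2-addition of a dialkylzinc, in which the (−)-DAIB–zinc chelate delivers ethyl to the Si face of the aryl aldehyde and so sets the (S)-carbinol centre (high ee is typical for benzaldehydes).

Step 3
Reactants: 5 (S)-1-{3,4-dimethoxy-5-[(triisopropylsilyl)oxy]phenyl}propan-1-ol; 6 but-2-ynoic acid
Product: 7 (S)-1-{3,4-dimethoxy-5-[(triisopropylsilyl)oxy]phenyl}propyl but-2-ynoate
Conditions: 6 (1.5 equiv), DCC (1.5 equiv), DMAP (0.1 equiv), CH2Cl2, −20 °C → rt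
Reagents that add atoms: but-2-ynoic acid, CC#CC(=O)O
Why: Steglich esterification acylates the hydroxyl oxygen without touching the benzylic C–O bond, so the (S) centre is carried over unchanged, and the alkynoic acid has no alkene geometry to lose on activation.

Step 4
Reactants: 7 (S)-1-{3,4-dimethoxy-5-[(triisopropylsilyl)oxy]phenyl}propyl but-2-ynoate; 8 diisobutylaluminium hydride; 9 formaldehyde
Product: 11 (S)-1-{3,4-dimethoxy-5-[(triisopropylsilyl)oxy]phenyl}propyl (Z)-2-(hydroxymethyl)but-2-enoate, via α-alumino enoate 10 (not isolated)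
Conditions: iBu2AlH (1.3 equiv), N-methylmorpholine N-oxide (2 equiv), THF, 0 °C, 1 h; then CH2O (gas, excess), 0 °C → rt, 3 h; aq. KNaC4H4O6
Reagents that add atoms: formaldehyde, C=O
Why: Reductive aldol (vinylalumination), in which syn 1,4-hydroalumination of the ynoate gives the α-alumino enoate (aluminium allenolate) that adds intermolecularly to formaldehyde on the side of the small β-hydrogen, so the new C–CH2OH bond lies trans to the methyl group and the (Z)-enoate results while the remote (S) centre is untouched.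

Step 5
Reactants: 11 (S)-1-{3,4-dimethoxy-5-[(triisopropylsilyl)oxy]phenyl}propyl (Z)-2-(hydroxymethyl)but-2-enoate; 12 angelic acid; 13 2,4,6-trichlorobenzoyl chloride
Product: 15 (S)-1-{3,4-dimethoxy-5-[(triisopropylsilyl)oxy]phenyl}propyl (Z)-2-({[(Z)-2-methylbut-2-enoyl]oxy}methyl)but-2-enoate, via mixed anhydride 14 (not isolated)
Conditions: 12 (1.5 equiv), 13 (1.5 equiv), Et3N (3 equiv), toluene, rt, 2 h; then 11, 60–70 °C, 12 h (no DMAP)
Reagents that add atoms: angelic acid, C/C=C(/C)C(=O)O
Why: Yamaguchi-type esterification through the hindered mixed anhydride without a nucleophilic catalyst acylates the unhindered primary allylic alcohol at the angeloyl carbonyl and avoids the DMAP-induced Z-to-E isomerisation that angelic acid is prone to, with no stereocentre formed or touched.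

Step 6
Reactants: 15 (S)-1-{3,4-dimethoxy-5-[(triisopropylsilyl)oxy]phenyl}propyl (Z)-2-({[(Z)-2-methylbut-2-enoyl]oxy}methyl)but-2-enoate
Product: 16 (S)-1-(3-hydroxy-4,5-dimethoxyphenyl)propyl (Z)-2-({[(Z)-2-methylbut-2-enoyl]oxy}methyl)but-2-enoate
Conditions: Bu4NF (1.1 equiv), AcOH (1.5 equiv), THF, 0 °C, 30 min
Reagents that add atoms: none
Why: Fluoride-mediated desilylation of the aryl silyl ether, buffered with AcOH so that neither phenoxide nor fluoride attacks the allylic angelate, the benzylic ester or the two (Z)-enoates, frees the phenol without involving the (S) centre.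

**Compound list**
1 | 3-hydroxy-4,5-dimethoxybenzaldehyde | O=Cc1cc(O)c(OC)c(OC)c1 | starting material
2 | chlorotriisopropylsilane | CC(C)[Si](Cl)(C(C)C)C(C)C | starting material
3 | 3,4-dimethoxy-5-[(triisopropylsilyl)oxy]benzaldehyde | O=Cc1cc(O[Si](C(C)C)(C(C)C)C(C)C)c(OC)c(OC)c1 | intermediate
4 | diethylzinc | CC[Zn]CC | starting material
5 | (S)-1-{3,4-dimethoxy-5-[(triisopropylsilyl)oxy]phenyl}propan-1-ol | CC[C@H](O)c1cc(O[Si](C(C)C)(C(C)C)C(C)C)c(OC)c(OC)c1 | intermediate
6 | but-2-ynoic acid | CC#CC(=O)O | starting material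
7 | (S)-1-{3,4-dimethoxy-5-[(triisopropylsilyl)oxy]phenyl}propyl but-2-ynoate | CC#CC(=O)O[C@@H](CC)c1cc(O[Si](C(C)C)(C(C)C)C(C)C)c(OC)c(OC)c1 | intermediate
8 | diisobutylaluminium hydride | CC(C)C[AlH]CC(C)C | starting material
9 | formaldehyde (monomer, from cracked paraformaldehyde) | C=O | starting material
10 | (S)-1-{3,4-dimethoxy-5-[(triisopropylsilyl)oxy]phenyl}propyl (E)-2-(diisobutylalumanyl)but-2-enoate (α-alumino enoate, methyl cis to the ester carbonyl) | C/C=C(/[Al](CC(C)C)CC(C)C)C(=O)O[C@@H](CC)c1cc(O[Si](C(C)C)(C(C)C)C(C)C)c(OC)c(OC)c1 | intermediate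
11 | (S)-1-{3,4-dimethoxy-5-[(triisopropylsilyl)oxy]phenyl}propyl (Z)-2-(hydroxymethyl)but-2-enoate | C/C=C(/CO)C(=O)O[C@@H](CC)c1cc(O[Si](C(C)C)(C(C)C)C(C)C)c(OC)c(OC)c1 | intermediate
12 | angelic acid, (Z)-2-methylbut-2-enoic acid | C/C=C(/C)C(=O)O | starting material
13 | 2,4,6-trichlorobenzoyl chloride | O=C(Cl)c1c(Cl)cc(Cl)cc1Cl | starting material
14 | (Z)-2-methylbut-2-enoic 2,4,6-trichlorobenzoic anhydride (mixed anhydride) | C/C=C(/C)C(=O)OC(=O)c1c(Cl)cc(Cl)cc1Cl | intermediate
15 | (S)-1-{3,4-dimethoxy-5-[(triisopropylsilyl)oxy]phenyl}propyl (Z)-2-({[(Z)-2-methylbut-2-enoyl]oxy}methyl)but-2-enoate | C/C=C(/C)C(=O)OC/C(=C/C)C(=O)O[C@@H](CC)c1cc(O[Si](C(C)C)(C(C)C)C(C)C)c(OC)c(OC)c1 | intermediate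
16 | (S)-1-(3-hydroxy-4,5-dimethoxyphenyl)propyl (Z)-2-({[(Z)-2-methylbut-2-enoyl]oxy}methyl)but-2-enoate | C/C=C(/C)C(=O)OC/C(=C/C)C(=O)O[C@@H](CC)c1cc(O)c(OC)c(OC)c1 | target

**Totals**
Total step count: 6. Longest linear sequence: 6 steps (1 → 16).

**Steps most likely to fail, with fallbacks**

Step 4 (reductive aldol). The risks are incomplete 1,4-hydroalumination, competing reduction of the ester, and poor capture of gaseous formaldehyde. The fallback sets out from 7 and comes back to the route at 11. Pd(PPh3)4-catalysed syn hydrostannation of 7 with Bu3SnH (THF, rt) places tin on the α-carbon and gives (S)-1-{3,4-dimethoxy-5-[(triisopropylsilyl)oxy]phenyl}propyl (E)-2-(tributylstannyl)but-2-enoate F1. Treatment with I2 in CH2Cl2 at 0 °C exchanges tin for iodine with retention and gives (S)-1-{3,4-dimethoxy-5-[(triisopropylsilyl)oxy]phenyl}propyl (E)-2-iodobut-2-enoate F2. Stille coupling of this iodide with (tributylstannyl)methanol (Pd(PPh3)4, dioxane, 80 °C) then installs the CH2OH group with retention of the alkene geometry and delivers 11.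

Step 5 (angeloylation). The risks are Z-to-E leakage of the activated angeloyl group and sluggish acylation in the absence of DMAP. The fallback sets out from 11 and comes back to the route at 15, and it activates the alcohol instead of the acid. Methanesulfonic anhydride with iPr2NEt in CH2Cl2 at −20 °C gives the allylic mesylate (S)-1-{3,4-dimethoxy-5-[(triisopropylsilyl)oxy]phenyl}propyl (Z)-2-{[(methylsulfonyl)oxy]methyl}but-2-enoate F3. SN2 displacement with caesium angelate (12, Cs2CO3, DMF, 0 °C) then gives 15; angelic acid is never turned into an acyl donor, so its geometry cannot drift.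

Step 6 (final desilylation). The risk is attack of fluoride or phenoxide on the allylic angelate or the enoates of the finished diester. The fallback sets out from 11 and comes back to the route at 16. Compound 11, which has no allylic ester yet, is desilylated first (Bu4NF/AcOH, THF, 0 °C) to give (S)-1-(3-hydroxy-4,5-dimethoxyphenyl)propyl (Z)-2-(hydroxymethyl)but-2-enoate F4. A Mitsunobu esterification of F4 with angelic acid 12 (PPh3, diisopropyl azodicarboxylate, THF, 0 °C) then acylates only the primary allylic alcohol, because the carboxylic acid (pKa about 4) and not the phenol (pKa about 10) serves as the pronucleophile, and gives target 16 directly.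

**Further compounds**
F1 | step 4 | (S)-1-{3,4-dimethoxy-5-[(triisopropylsilyl)oxy]phenyl}propyl (E)-2-(tributylstannyl)but-2-enoate | C/C=C(/[Sn](CCCC)(CCCC)CCCC)C(=O)O[C@@H](CC)c1cc(O[Si](C(C)C)(C(C)C)C(C)C)c(OC)c(OC)c1
F2 | step 4 | (S)-1-{3,4-dimethoxy-5-[(triisopropylsilyl)oxy]phenyl}propyl (E)-2-iodobut-2-enoate | C/C=C(/I)C(=O)O[C@@H](CC)c1cc(O[Si](C(C)C)(C(C)C)C(C)C)c(OC)c(OC)c1
F3 | step 5 | (S)-1-{3,4-dimethoxy-5-[(triisopropylsilyl)oxy]phenyl}propyl (Z)-2-{[(methylsulfonyl)oxy]methyl}but-2-enoate | C/C=C(/COS(C)(=O)=O)C(=O)O[C@@H](CC)c1cc(O[Si](C(C)C)(C(C)C)C(C)C)c(OC)c(OC)c1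
F4 | step 6 | (S)-1-(3-hydroxy-4,5-dimethoxyphenyl)propyl (Z)-2-(hydroxymethyl)but-2-enoate | C/C=C(/CO)C(=O)O[C@@H](CC)c1cc(O)c(OC)c(OC)c1
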